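## The problem

The target is a 2,3-cis-flavan-3-ol gallate. Its chroman core joins the phloroglucinol ring A to the pyran ring C through C4a–C8a, ring B (3,5-dihydroxy-4-methoxyphenyl) sits on C2, and a galloyl ester sits on the C3 oxygen. The only stereocentres are C2 (R) and C3 (R). They are cis, the less stable arrangement, so any closure of ring C through a benzylic cation at C2 drifts to trans; the cis relation must come from a stereospecific bond formation. The secure order is to fix the C2 and C3 oxygens together in an open chain by one reagent-controlled event and then close O1–C2 with clean inversion. C3 cannot be used afterwards to correct C2 without losing the absolute configuration. The seven phenolic hydroxyls are easily oxidised and, once free, allow base-induced epimerisation at C2 and acyl migration. They must therefore stay masked by groups that leave under neutral conditions at the end, and the 4'-methyl ether must be present from the outset. The ester has to be made late, on a C3 hydroxyl unveiled orthogonally to the phenol protection. The feature that opens a short entry to ring A is that C4a, C5, C6, C7, C8 and C8a carry oxygen on every second carbon (C5, C7, C8a) and the alkyl carbon C4 on C4a. This is a triketide folded by a C4a–C8a bond, and the same six carbons and three oxygens are present, unfolded, in a 6-alkyl-4-alkoxy-2-pyrone. After the fold the C5 and C8a hydroxyls are equivalent, so either can become O1.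

## Retrosynthesis

**Ester and phenol protection.** The target 23 is reached from the heptabenzyl ether 22 by hydrogenolysis, which is neutral and spares the ester, the methyl ether and the C2–O1 bond. 22 is cut at the acyl–O3 bond into the flavan-3-ol 20 and the acid 21. Acylating last keeps the ester out of every basic step. The forward reaction must acylate a hindered axial alcohol without touching C2.

**Ring C, O1–C2.** 20 is 19 without its methoxymethyl group, 19 is the benzyl ether of phenol 18, and 18 is cut at O1–C2 to the open-chain alcohol 17. A cut at O1–C8a would need an aryl halide and would close with retention at C2. A cut at C4–C4a on a finished phloroglucinol gives no hold on C3. The O1–C2 cut lets the cis relation be set as an erythro chain plus inversion. Because the two phenols of 17 flank the chain symmetrically, no regiochemical question arises. 17 is the desilylated form of 16. The forward closure must be an SN2 displacement at a benzylic carbon with no ionisation.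

**Ring A, C4a–C8a.** The resorcinol 16 is unfolded at C4a–C8a to the pyrone 13, its constitutional isomer. This removes an aromatic ring from the problem and replaces it by a lactone in which C5, C7 and C8a are already oxygenated and the C6=C7 double bond is already cis. It also avoids any differentiation of three phenols. The forward reaction must deprotonate C4a, open the lactone and acylate C4a with C8a without intermolecular condensation.

**Side chain, C4–C4a.** 13 is the methoxymethyl ether of alcohol 12, and 12 is cut between C4 and C4a into the methylpyrone 10 and the epoxide 8. The lateral carbon of 10 is the known site of metalation, and the terminal epoxide carbon of 8 is the only unhindered electrophilic site. The cut delivers the C3 hydroxyl free for separate protection. 10 is the benzyl ether of 9, which supplies all six carbons of ring A.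

**Stereocentres, epoxide and C2–C3.** 8 is the silyl ether of epoxy alcohol 7, and 7 comes from the racemic allylic alcohol 6 by Sharpless kinetic resolution. That one step selects C2 and creates C3 in the erythro relation. 6 is cut at C2–C3 into aldehyde 4 and the vinyl Grignard reagent 5. A dihydroxylation route would give the threo series and a separate inversion, so the epoxide route is shorter.

**Ring B.** 4 comes from alcohol 3, 3 from ester 2, and 2 from the commercial 4-O-methyl gallate 1 by benzylation of its two equivalent phenols. The methyl ether is thus never installed selectively.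

## Roads not taken

**Alternative 1:** Ring C is cut at C4–C4a, C3–C4 and O1–C2 at once. Forward, 3,5-bis(benzyloxy)phenol A1 and formaldehyde A2 would form an ortho-quinone methide, which adds as a heterodiene to the (Z)-enol gallate A3. The adduct A4 is identical with 22.
- Merits: rings A and B and the ester arrive preformed, the cis relation follows from the Z alkene in a suprafacial addition, and the route would be less than half as long as the chosen one.
- Weak points: the alkene is polarised in two opposing senses. The enol oxygen directs its own carbon to the methide oxygen, while the aryl group directs the benzylic carbon there, and only the second gives a flavan. The unsubstituted methide offers a chiral catalyst no handle, so absolute control is unsecured. A1 and A2 tend to over-condense, and A3 can transfer its acyl group to A1.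
- Comparison: this road is clearly better in step count. The chosen plan offers a reagent-controlled source of both stereocentres and an unambiguous regiochemistry in every bond formation.

**Alternative 2:** Ring A is cut at C4a–C5, C8–C8a and C5–C6. Forward, the siloxyalkyne A5 and 3-(benzyloxy)cyclobut-2-en-1-one A6 are heated in a Danheiser benzannulation ([2+2] addition of the vinylketene, ring opening, 6π closure) to give the resorcinol monosilyl ether A7.
- Merits: the ring-forming reaction is established for siloxyalkynes, is thermal and neutral, and delivers the two ortho oxygens already differentiated. A5 would come from epoxide 8 by an acetylide opening, which is more dependable than the pyrone coupling of the chosen plan.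
- Weak points: A5 needs an extra oxidation and silylation of the alkyne and is acid-labile. A6 is not a catalogue compound and is thermally sensitive. Both must be made in several steps for a ring whose atoms 9 supplies from the bottle.
- Comparison: on precedent this road is the stronger one. The chosen plan offers atom and reagent economy, and the fact that its two ortho hydroxyls need no differentiation; it carries the risk of an untested isomerisation.

**Alternative 3:** Ring C is cut at C3=C4. Forward, ring-closing metathesis with a ruthenium benzylidene catalyst bearing an N-heterocyclic carbene (second-generation Grubbs type) joins the styrene carbon and the enol ester carbon of the diene A8, giving the 2H-chromene A9. Hydrogenation anti to the C2 aryl group would set C3 and remove the benzyl groups in one operation.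
- Merits: the gallate is in place before closure, only one stereocentre has to be made, and the end game is one step.
- Weak points: a 1,1-disubstituted enol ester and a doubly ortho-substituted styrene are both poor metathesis partners. In the ketone precursor of A8, C2 is benzylic, α to oxygen and α to the carbonyl, so it is easily racemised. A9 can open electrocyclically to an ortho-quinone methide, which also erases C2. The allylic, benzylic C2–O1 bond of A9 is exposed to hydrogenolysis.
- Comparison: this road is more convergent. The chosen plan keeps C2 sp3 and non-enolisable from the step that sets it to the end.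

Key step: step 10

Remark on the chemistry: atoms of open-chain and pyrone intermediates are referred to by the flavan numbers they acquire in the target (O1, C2, C3, C4, C4a, C5 to C8, C8a). Compounds 1, 5, 9 and 21 are taken as catalogue chemicals.

## Route

Step 1
Reactants: 1 methyl 3,5-dihydroxy-4-methoxybenzoate
Product: 2 methyl 3,5-bis(benzyloxy)-4-methoxybenzoate
Conditions: BnBr, K2CO3, DMF, 60 °C
Reagents that add atoms: benzyl bromide, BrCc1ccccc1
Why: Williamson etherification of two equivalent phenols; the methyl ether is already in place, so no regiochemical question arises.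

Step 2
Reactants: 2 methyl 3,5-bis(benzyloxy)-4-methoxybenzoate
Product: 3 [3,5-bis(benzyloxy)-4-methoxyphenyl]methanol
Conditions: LiAlH4, THF, 0 °C to rt
Reagents that add atoms: none
Why: Hydride reduction of an aryl ester to the benzylic alcohol; benzyl and methyl aryl ethers are inert.

Step 3
Reactants: 3 [3,5-bis(benzyloxy)-4-methoxyphenyl]methanol
Product: 4 3,5-bis(benzyloxy)-4-methoxybenzaldehyde
Conditions: MnO2 (activated), CH2Cl2, rt
Reagents that add atoms: none
Why: Manganese dioxide oxidises benzylic alcohols to aldehydes and stops there.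

Step 4
Reactants: 4 3,5-bis(benzyloxy)-4-methoxybenzaldehyde; 5 vinylmagnesium bromide
Product: 6 racemic 1-[3,5-bis(benzyloxy)-4-methoxyphenyl]prop-2-en-1-ol
Conditions: THF, −78 to 0 °C; aq. NH4Cl
Reagents that add atoms: none
Why: Grignard addition to an aromatic aldehyde forms the C2–C3 bond and gives the racemic secondary allylic alcohol needed for kinetic resolution.

Step 5
Reactants: 6 racemic 1-[3,5-bis(benzyloxy)-4-methoxyphenyl]prop-2-en-1-ol
Product: 7 (S)-[3,5-bis(benzyloxy)-4-methoxyphenyl][(2R)-oxiran-2-yl]methanol
Conditions: Ti(OiPr)4 (0.2 equiv), L-(+)-diisopropyl tartrate (0.3 equiv), t-BuOOH (0.5 equiv), 4 Å sieves, CH2Cl2, −20 °C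
Reagents that add atoms: tert-butyl hydroperoxide, CC(C)(C)OO
Why: Sharpless kinetic resolution: the titanium–L-(+)-tartrate catalyst should epoxidise the (R)-enantiomer of 6 much faster than the (S)-enantiomer and deliver oxygen to the face that gives the erythro epoxy alcohol. C2 (S at this stage) is thus selected from the racemate and C3 (R) is set by the catalyst in the same event; the reaction is stopped short of half conversion and (S)-6 remains.

Step 6
Reactants: 7 (S)-[3,5-bis(benzyloxy)-4-methoxyphenyl][(2R)-oxiran-2-yl]methanol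
Product: 8 tert-butyl{(S)-[3,5-bis(benzyloxy)-4-methoxyphenyl][(2R)-oxiran-2-yl]methoxy}dimethylsilane
Conditions: TBSCl, imidazole, DMF, rt
Reagents that add atoms: tert-butyldimethylsilyl chloride, CC(C)(C)[Si](C)(C)Cl
Why: Silylation of the secondary alcohol blocks Payne rearrangement in the basic coupling and marks the C2 oxygen as the one to be released by fluoride later.

Step 7
Reactants: 9 4-hydroxy-6-methyl-2H-pyran-2-one
Product: 10 4-(benzyloxy)-6-methyl-2H-pyran-2-one
Conditions: BnBr, DBU, MeCN, rt
Reagents that add atoms: benzyl bromide, BrCc1ccccc1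
Why: O-alkylation of the vinylogous acid with an amidine base; the benzyl enol ether will become the C7 benzyl ether of ring A.

Step 8
Reactants: 10 4-(benzyloxy)-6-methyl-2H-pyran-2-one; 8 tert-butyl{(S)-[3,5-bis(benzyloxy)-4-methoxyphenyl][(2R)-oxiran-2-yl]methoxy}dimethylsilane
Product: 12 4-(benzyloxy)-6-{(3R,4S)-4-[3,5-bis(benzyloxy)-4-methoxyphenyl]-4-[(tert-butyldimethylsilyl)oxy]-3-hydroxybutyl}-2H-pyran-2-one, via lithiated pyrone 11 (not isolated)
Conditions: 10, LiN(iPr)2, THF, −78 °C; then 8, BF3·OEt2, −78 °C; aq. NH4Cl at −78 °C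
Reagents that add atoms: none
Why: Lateral lithiation of 4-alkoxy-6-methyl-2-pyrones with a lithium amide is the established way to functionalise the methyl group. BF3·OEt2 activates the terminal epoxide at low temperature so that the delocalised carbanion opens it by SN2 attack at the unhindered CH2 (C4), forming C4–C4a and leaving C2 and C3 untouched.

Step 9
Reactants: 12 4-(benzyloxy)-6-{(3R,4S)-4-[3,5-bis(benzyloxy)-4-methoxyphenyl]-4-[(tert-butyldimethylsilyl)oxy]-3-hydroxybutyl}-2H-pyran-2-one
Product: 13 4-(benzyloxy)-6-{(3R,4S)-4-[3,5-bis(benzyloxy)-4-methoxyphenyl]-4-[(tert-butyldimethylsilyl)oxy]-3-(methoxymethoxy)butyl}-2H-pyran-2-one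
Conditions: MOMCl, iPr2NEt, Bu4NI (cat.), CH2Cl2, 0 to 40 °C
Reagents that add atoms: chloromethyl methyl ether, COCCl
Why: Acetal protection of the C3 hydroxyl under non-nucleophilic amine base, which the pyrone tolerates; the group is stable to strong base, fluoride and Mitsunobu conditions and is orthogonal to silyl and benzyl ethers.

Step 10
Reactants: 13 4-(benzyloxy)-6-{(3R,4S)-4-[3,5-bis(benzyloxy)-4-methoxyphenyl]-4-[(tert-butyldimethylsilyl)oxy]-3-(methoxymethoxy)butyl}-2H-pyran-2-one
Product: 16 5-(benzyloxy)-2-{(2R,3S)-3-[3,5-bis(benzyloxy)-4-methoxyphenyl]-3-[(tert-butyldimethylsilyl)oxy]-2-(methoxymethoxy)propyl}benzene-1,3-diol, via potassium lateral dienolate 14 (not isolated), via dienylketene enolate 15 (not isolated)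
Conditions: KN(SiMe3)2 (3 equiv), 18-crown-6, THF (0.01 M), −78 °C, then warm to 60 °C; aq. NH4Cl
Reagents that add atoms: none
Why: Proposed new method: the silylamide should remove a proton from the lateral carbon C4a, the thermodynamic site of metalation of 6-alkyl-4-alkoxy-2-pyrones, to give the extended lactone enolate 14. On warming, 14 should expel the ring oxygen from the enolate carbon C8a in an E1cB step, giving the ketene 15 in which that oxygen has become the enolate C5(O−)=C4a. After rotation about C5–C6 the enolate carbon C4a acylates the ketene carbon C8a, and proton transfer aromatises the cyclohexadienone to the bis-phenoxide of 16. The closest known reactions are the base-induced Claisen recyclisation of pyrone-masked polyketides to acylphloroglucinols, the E1cB formation of ketenes from aryl ester enolates, and the dienylketene-to-phenol closure of the Danheiser benzannulation. Ring A closes by a 6-exo-dig C-acylation of the enolate, equivalent to a 6π-electrocyclisation of the oxido-dienylketene; no stereocentre is formed, and C2 and C3 are remote from any acidic position. The step needs C- over O-acylation, and the substrate secures this because O-acylation only regenerates 14 while C-acylation is made irreversible by aromatisation. Only C4a can reach C8a through a six-membered transition state, and the cis C6=C7 geometry is inherited from the pyrone ring. The potassium silylamide is chosen over a lithium dialkylamide because its conjugate acid does not add to ketenes. Three equivalents and high dilution keep neutral pyrone and acidic product from meeting the anion, which is what suppresses intermolecular condensation.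

Step 11
Reactants: 16 5-(benzyloxy)-2-{(2R,3S)-3-[3,5-bis(benzyloxy)-4-methoxyphenyl]-3-[(tert-butyldimethylsilyl)oxy]-2-(methoxymethoxy)propyl}benzene-1,3-diol
Product: 17 5-(benzyloxy)-2-{(2R,3S)-3-[3,5-bis(benzyloxy)-4-methoxyphenyl]-3-hydroxy-2-(methoxymethoxy)propyl}benzene-1,3-diol
Conditions: Bu4NF, AcOH, THF, 0 °C to rt
Reagents that add atoms: none
Why: Fluoride desilylation, buffered so that the electron-rich resorcinol is not kept as a phenoxide; acetal and benzyl ethers are inert, and any silyl group that had migrated to a phenol in step 10 is removed as well.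

Step 12
Reactants: 17 5-(benzyloxy)-2-{(2R,3S)-3-[3,5-bis(benzyloxy)-4-methoxyphenyl]-3-hydroxy-2-(methoxymethoxy)propyl}benzene-1,3-diol
Product: 18 (2R,3R)-7-(benzyloxy)-2-[3,5-bis(benzyloxy)-4-methoxyphenyl]-3-(methoxymethoxy)-3,4-dihydro-2H-1-benzopyran-5-ol
Conditions: PPh3, DIAD (betaine preformed at 0 °C), then 17, THF (0.02 M), 0 °C
Reagents that add atoms: none
Why: Intramolecular Mitsunobu etherification, a known way to close the pyran ring of flavans: the benzylic C2 hydroxyl is activated as the oxyphosphonium ion and displaced by an ortho phenol in a 6-exo-tet SN2 step. C2 is inverted from S to R, which turns the erythro chain into the 2,3-cis ring; the two phenols are equivalent, so either gives the same product.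

Step 13
Reactants: 18 (2R,3R)-7-(benzyloxy)-2-[3,5-bis(benzyloxy)-4-methoxyphenyl]-3-(methoxymethoxy)-3,4-dihydro-2H-1-benzopyran-5-ol
Product: 19 (2R,3R)-5,7-bis(benzyloxy)-2-[3,5-bis(benzyloxy)-4-methoxyphenyl]-3-(methoxymethoxy)-3,4-dihydro-2H-1-benzopyran
Conditions: BnBr, K2CO3, DMF, rt
Reagents that add atoms: benzyl bromide, BrCc1ccccc1
Why: Williamson etherification of the remaining phenol, so that only the C3 oxygen will be free for acylation.

Step 14
Reactants: 19 (2R,3R)-5,7-bis(benzyloxy)-2-[3,5-bis(benzyloxy)-4-methoxyphenyl]-3-(methoxymethoxy)-3,4-dihydro-2H-1-benzopyran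
Product: 20 (2R,3R)-5,7-bis(benzyloxy)-2-[3,5-bis(benzyloxy)-4-methoxyphenyl]-3,4-dihydro-2H-1-benzopyran-3-ol
Conditions: HCl (cat.), MeOH/THF, 45 °C
Reagents that add atoms: none
Why: Acid-catalysed acetal exchange with methanol frees the C3 hydroxyl; aryl benzyl ethers and the fully etherified flavan are stable to dilute acid.

Step 15
Reactants: 20 (2R,3R)-5,7-bis(benzyloxy)-2-[3,5-bis(benzyloxy)-4-methoxyphenyl]-3,4-dihydro-2H-1-benzopyran-3-ol; 21 3,4,5-tris(benzyloxy)benzoic acid
Product: 22 (2R,3R)-5,7-bis(benzyloxy)-2-[3,5-bis(benzyloxy)-4-methoxyphenyl]-3,4-dihydro-2H-1-benzopyran-3-yl 3,4,5-tris(benzyloxy)benzoate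
Conditions: DCC, DMAP, CH2Cl2, rt
Reagents that add atoms: none
Why: Steglich esterification; the acylpyridinium intermediate acylates the hindered axial C3 alcohol with retention, since no bond to C3 is broken.

Step 16
Reactants: 22 (2R,3R)-5,7-bis(benzyloxy)-2-[3,5-bis(benzyloxy)-4-methoxyphenyl]-3,4-dihydro-2H-1-benzopyran-3-yl 3,4,5-tris(benzyloxy)benzoate
Product: 23 4'-O-methylepigallocatechin-3-O-gallate, (2R,3R)-5,7-dihydroxy-2-(3,5-dihydroxy-4-methoxyphenyl)-3,4-dihydro-2H-1-benzopyran-3-yl 3,4,5-trihydroxybenzoate
Conditions: H2 (1 atm), Pd(OH)2 on carbon, THF/MeOH, rt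
Reagents that add atoms: none
Why: Hydrogenolysis of seven aryl benzyl ethers under neutral conditions, which should leave the methyl ether, the ester and the cyclic benzylic C2–O1 bond intact and avoid base-induced epimerisation of the free polyphenol.

## Compound list

1 | methyl 3,5-dihydroxy-4-methoxybenzoate | COC(=O)c1cc(O)c(OC)c(O)c1 | starting material
2 | methyl 3,5-bis(benzyloxy)-4-methoxybenzoate | COC(=O)c1cc(OCc2ccccc2)c(OC)c(OCc2ccccc2)c1 | intermediate
3 | [3,5-bis(benzyloxy)-4-methoxyphenyl]methanol | COc1c(OCc2ccccc2)cc(CO)cc1OCc1ccccc1 | intermediate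
4 | 3,5-bis(benzyloxy)-4-methoxybenzaldehyde | COc1c(OCc2ccccc2)cc(C=O)cc1OCc1ccccc1 | intermediate
5 | vinylmagnesium bromide | C=C[Mg]Br | starting material
6 | racemic 1-[3,5-bis(benzyloxy)-4-methoxyphenyl]prop-2-en-1-ol | COc1c(OCc2ccccc2)cc(C(O)C=C)cc1OCc1ccccc1 | intermediate
7 | (S)-[3,5-bis(benzyloxy)-4-methoxyphenyl][(2R)-oxiran-2-yl]methanol | COc1c(OCc2ccccc2)cc(cc1OCc1ccccc1)[C@H](O)[C@H]1CO1 | intermediate
8 | tert-butyl{(S)-[3,5-bis(benzyloxy)-4-methoxyphenyl][(2R)-oxiran-2-yl]methoxy}dimethylsilane | COc1c(OCc2ccccc2)cc(cc1OCc1ccccc1)[C@H](O[Si](C)(C)C(C)(C)C)[C@H]1CO1 | intermediate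
9 | 4-hydroxy-6-methyl-2H-pyran-2-one | Cc1cc(O)cc(=O)o1 | starting material
10 | 4-(benzyloxy)-6-methyl-2H-pyran-2-one | Cc1cc(OCc2ccccc2)cc(=O)o1 | intermediate
11 | lithium 4-(benzyloxy)-6-methylidene-6H-pyran-2-olate (lithiated pyrone) | [Li+].C=C1C=C(OCc2ccccc2)C=C([O-])O1 | intermediate (not isolated)
12 | 4-(benzyloxy)-6-{(3R,4S)-4-[3,5-bis(benzyloxy)-4-methoxyphenyl]-4-[(tert-butyldimethylsilyl)oxy]-3-hydroxybutyl}-2H-pyran-2-one | COc1c(OCc2ccccc2)cc(cc1OCc1ccccc1)[C@H](O[Si](C)(C)C(C)(C)C)[C@H](O)CCc1cc(OCc2ccccc2)cc(=O)o1 | intermediate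
13 | 4-(benzyloxy)-6-{(3R,4S)-4-[3,5-bis(benzyloxy)-4-methoxyphenyl]-4-[(tert-butyldimethylsilyl)oxy]-3-(methoxymethoxy)butyl}-2H-pyran-2-one | COc1c(OCc2ccccc2)cc(cc1OCc1ccccc1)[C@H](O[Si](C)(C)C(C)(C)C)[C@H](OCOC)CCc1cc(OCc2ccccc2)cc(=O)o1 | intermediate
14 | potassium lateral dienolate of 13 (6-alkylidene-4-benzyloxy-6H-pyran-2-olate) | [K+].COc1c(OCc2ccccc2)cc(cc1OCc1ccccc1)[C@H](O[Si](C)(C)C(C)(C)C)[C@H](OCOC)CC=C1C=C(OCc2ccccc2)C=C([O-])O1 | intermediate (not isolated)
15 | dienylketene enolate (ketene at C8a, benzyl enol ether at C7, potassium enolate C5(O−)=C4a) | [K+].COc1c(OCc2ccccc2)cc(cc1OCc1ccccc1)[C@H](O[Si](C)(C)C(C)(C)C)[C@H](OCOC)CC=C([O-])/C=C(OCc2ccccc2)\C=C=O | intermediate (not isolated)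
16 | 5-(benzyloxy)-2-{(2R,3S)-3-[3,5-bis(benzyloxy)-4-methoxyphenyl]-3-[(tert-butyldimethylsilyl)oxy]-2-(methoxymethoxy)propyl}benzene-1,3-diol | COc1c(OCc2ccccc2)cc(cc1OCc1ccccc1)[C@H](O[Si](C)(C)C(C)(C)C)[C@H](OCOC)Cc1c(O)cc(OCc2ccccc2)cc1O | intermediate
17 | 5-(benzyloxy)-2-{(2R,3S)-3-[3,5-bis(benzyloxy)-4-methoxyphenyl]-3-hydroxy-2-(methoxymethoxy)propyl}benzene-1,3-diol | COc1c(OCc2ccccc2)cc(cc1OCc1ccccc1)[C@H](O)[C@H](OCOC)Cc1c(O)cc(OCc2ccccc2)cc1O | intermediate
18 | (2R,3R)-7-(benzyloxy)-2-[3,5-bis(benzyloxy)-4-methoxyphenyl]-3-(methoxymethoxy)-3,4-dihydro-2H-1-benzopyran-5-ol | COc1c(OCc2ccccc2)cc(cc1OCc1ccccc1)[C@H]1Oc2cc(OCc3ccccc3)cc(O)c2C[C@H]1OCOC | intermediate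
19 | (2R,3R)-5,7-bis(benzyloxy)-2-[3,5-bis(benzyloxy)-4-methoxyphenyl]-3-(methoxymethoxy)-3,4-dihydro-2H-1-benzopyran | COc1c(OCc2ccccc2)cc(cc1OCc1ccccc1)[C@H]1Oc2cc(OCc3ccccc3)cc(OCc3ccccc3)c2C[C@H]1OCOC | intermediate
20 | (2R,3R)-5,7-bis(benzyloxy)-2-[3,5-bis(benzyloxy)-4-methoxyphenyl]-3,4-dihydro-2H-1-benzopyran-3-ol | COc1c(OCc2ccccc2)cc(cc1OCc1ccccc1)[C@H]1Oc2cc(OCc3ccccc3)cc(OCc3ccccc3)c2C[C@H]1O | intermediate
21 | 3,4,5-tris(benzyloxy)benzoic acid | OC(=O)c1cc(OCc2ccccc2)c(OCc2ccccc2)c(OCc2ccccc2)c1 | starting material
22 | (2R,3R)-5,7-bis(benzyloxy)-2-[3,5-bis(benzyloxy)-4-methoxyphenyl]-3,4-dihydro-2H-1-benzopyran-3-yl 3,4,5-tris(benzyloxy)benzoate | COc1c(OCc2ccccc2)cc(cc1OCc1ccccc1)[C@H]1Oc2cc(OCc3ccccc3)cc(OCc3ccccc3)c2C[C@H]1OC(=O)c1cc(OCc2ccccc2)c(OCc2ccccc2)c(OCc2ccccc2)c1 | intermediate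
23 | 4'-O-methylepigallocatechin-3-O-gallate | COc1c(O)cc(cc1O)[C@H]1Oc2cc(O)cc(O)c2C[C@H]1OC(=O)c1cc(O)c(O)c(O)c1 | target

## Step count and least certain steps

Total: 16 steps. Longest linear sequence: 15 steps (1 to 23 through steps 1 to 6 and 8 to 16); step 7 is the only step off the main line.

**Step 10 (key step).** The lateral anion may fail to open to the ketene below the temperature at which it is consumed by condensation with traces of neutral pyrone. Deprotonation may be diverted to the ring CH at C8, or the ketene may be intercepted by an external nucleophile before C-acylation.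

Fallback with known chemistry, ring A brought in preformed: it sets out from epoxide 8 and returns at 19.
- The aryl ether 1,3-bis(benzyloxy)-5-{[2-(trimethylsilyl)ethoxy]methoxy}benzene F1, one step from the commercial phenol, is lithiated with n-BuLi between the acetal oxygen and a benzyloxy group.
- The aryllithium opens 8 at C4 in the presence of BF3·OEt2 to give the alcohol F2.
- The C3 hydroxyl of F2 is protected with MOMCl to give the acetal F3.
- Bu4NF in a dipolar solvent at 80 °C removes the aryl SEM group and the silyl ether together, giving the phenol alcohol F4.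
- Mitsunobu closure of F4 as in step 12 gives 19.

**Step 8.** The delocalised lithium dienolate may be too weak a nucleophile for the epoxide, or may be silenced by the Lewis acid. The Lewis acid may trigger rearrangement of the silyloxy epoxide, and the new alkoxide may accept the neighbouring silyl group by 1,2-migration.

Fallback, alkylation in place of epoxide opening: it sets out from 8 and returns at 13.
- LiI and AcOH in THF open 8 at the terminal carbon to the iodohydrin F5.
- MOMCl and iPr2NEt convert F5 into the iodide F6.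
- The lithiated pyrone 11 is alkylated with F6 in THF with a dipolar cosolvent, the established mode of reaction of this anion with primary iodides. This gives 13 directly.

**Step 12.** The activated benzylic C2 may ionise, which would cost stereospecificity, or may eliminate toward C3. The azodicarboxylate may also aminate the electron-rich resorcinol ring.

Fallback, closure with neighbouring-group control in place of direct SN2: it sets out from 16 and returns at 20.
- Me2BBr at −78 °C cleaves the acetal while C2 is still silylated, giving the alcohol F9.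
- Bu4NF then gives the erythro diol F10.
- HC(OEt)3 with pyridinium p-toluenesulfonate converts the diol into a cyclic orthoformate. Ionisation of this gives a dioxolanylium ion that holds C2, so the phenol can only enter anti to the departing oxygen, that is with inversion.
- Methanolysis of the formate esters with K2CO3 in MeOH gives the chroman diol F11.
- Selective benzylation of the phenol of F11 (BnBr, K2CO3) gives 20.

**Step 5.** The rate difference between the enantiomers of a terminal aryl vinyl carbinol may be too small for the epoxy alcohol to be formed in high enantiomeric purity near half conversion. The titanium alkoxide may also open the terminal epoxide.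

Fallback, resolution and epoxidation separated: it sets out from 6 and returns at 7.
- Lipase-catalysed acylation (Candida antarctica lipase B, vinyl acetate) takes the (R)-enantiomer, in line with the usual preference for secondary aryl carbinols, and gives the acetate F7.
- Methanolysis (K2CO3, MeOH) gives the enantiopure alcohol F8.
- F8 is epoxidised to completion with the same titanium–L-(+)-tartrate reagent in the matched sense. This gives 7 without dependence on a rate ratio.

## Further compounds

F1 | step 10 | 1,3-bis(benzyloxy)-5-{[2-(trimethylsilyl)ethoxy]methoxy}benzene | C[Si](C)(C)CCOCOc1cc(OCc2ccccc2)cc(OCc2ccccc2)c1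
F2 | step 10 | (1S,2R)-3-[2,4-bis(benzyloxy)-6-{[2-(trimethylsilyl)ethoxy]methoxy}phenyl]-1-[3,5-bis(benzyloxy)-4-methoxyphenyl]-1-[(tert-butyldimethylsilyl)oxy]propan-2-ol | COc1c(OCc2ccccc2)cc(cc1OCc1ccccc1)[C@H](O[Si](C)(C)C(C)(C)C)[C@H](O)Cc1c(OCOCC[Si](C)(C)C)cc(OCc2ccccc2)cc1OCc1ccccc1
F3 | step 10 | methoxymethyl ether of F2 at the C3 oxygen, (1S,2R) | COc1c(OCc2ccccc2)cc(cc1OCc1ccccc1)[C@H](O[Si](C)(C)C(C)(C)C)[C@H](OCOC)Cc1c(OCOCC[Si](C)(C)C)cc(OCc2ccccc2)cc1OCc1ccccc1
F4 | step 10 | 3,5-bis(benzyloxy)-2-{(2R,3S)-3-[3,5-bis(benzyloxy)-4-methoxyphenyl]-3-hydroxy-2-(methoxymethoxy)propyl}phenol | COc1c(OCc2ccccc2)cc(cc1OCc1ccccc1)[C@H](O)[C@H](OCOC)Cc1c(O)cc(OCc2ccccc2)cc1OCc1ccccc1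
F5 | step 8 | (1S,2S)-1-[3,5-bis(benzyloxy)-4-methoxyphenyl]-1-[(tert-butyldimethylsilyl)oxy]-3-iodopropan-2-ol | COc1c(OCc2ccccc2)cc(cc1OCc1ccccc1)[C@H](O[Si](C)(C)C(C)(C)C)[C@H](O)CI
F6 | step 8 | tert-butyl{[(1S,2S)-1-[3,5-bis(benzyloxy)-4-methoxyphenyl]-3-iodo-2-(methoxymethoxy)propyl]oxy}dimethylsilane | COc1c(OCc2ccccc2)cc(cc1OCc1ccccc1)[C@H](O[Si](C)(C)C(C)(C)C)[C@H](OCOC)CI
F7 | step 5 | (R)-1-[3,5-bis(benzyloxy)-4-methoxyphenyl]prop-2-en-1-yl acetate | COc1c(OCc2ccccc2)cc(cc1OCc1ccccc1)[C@H](OC(C)=O)C=C
F8 | step 5 | (R)-1-[3,5-bis(benzyloxy)-4-methoxyphenyl]prop-2-en-1-ol | COc1c(OCc2ccccc2)cc(cc1OCc1ccccc1)[C@H](O)C=C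
F9 | step 12 | 5-(benzyloxy)-2-{(2R,3S)-3-[3,5-bis(benzyloxy)-4-methoxyphenyl]-3-[(tert-butyldimethylsilyl)oxy]-2-hydroxypropyl}benzene-1,3-diol | COc1c(OCc2ccccc2)cc(cc1OCc1ccccc1)[C@H](O[Si](C)(C)C(C)(C)C)[C@H](O)Cc1c(O)cc(OCc2ccccc2)cc1O
F10 | step 12 | 5-(benzyloxy)-2-{(2R,3S)-3-[3,5-bis(benzyloxy)-4-methoxyphenyl]-2,3-dihydroxypropyl}benzene-1,3-diol | COc1c(OCc2ccccc2)cc(cc1OCc1ccccc1)[C@H](O)[C@H](O)Cc1c(O)cc(OCc2ccccc2)cc1O
F11 | step 12 | (2R,3R)-7-(benzyloxy)-2-[3,5-bis(benzyloxy)-4-methoxyphenyl]-3,4-dihydro-2H-1-benzopyran-3,5-diol | COc1c(OCc2ccccc2)cc(cc1OCc1ccccc1)[C@H]1Oc2cc(OCc3ccccc3)cc(O)c2C[C@H]1O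
A1 | alternative 1 | 3,5-bis(benzyloxy)phenol | Oc1cc(OCc2ccccc2)cc(OCc2ccccc2)c1
A2 | alternative 1 | formaldehyde | C=O
A3 | alternative 1 | (Z)-2-[3,5-bis(benzyloxy)-4-methoxyphenyl]ethenyl 3,4,5-tris(benzyloxy)benzoate | COc1c(OCc2ccccc2)cc(/C=C\OC(=O)c2cc(OCc3ccccc3)c(OCc3ccccc3)c(OCc3ccccc3)c2)cc1OCc1ccccc1
A4 | alternative 1 | (2R,3R)-5,7-bis(benzyloxy)-2-[3,5-bis(benzyloxy)-4-methoxyphenyl]-3,4-dihydro-2H-1-benzopyran-3-yl 3,4,5-tris(benzyloxy)benzoate (identical with 22) | COc1c(OCc2ccccc2)cc(cc1OCc1ccccc1)[C@H]1Oc2cc(OCc3ccccc3)cc(OCc3ccccc3)c2C[C@H]1OC(=O)c1cc(OCc2ccccc2)c(OCc2ccccc2)c(OCc2ccccc2)c1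
A5 | alternative 2 | tert-butyl{[(1S,2R)-1-[3,5-bis(benzyloxy)-4-methoxyphenyl]-2-(methoxymethoxy)-5-[(triisopropylsilyl)oxy]pent-4-yn-1-yl]oxy}dimethylsilane | COc1c(OCc2ccccc2)cc(cc1OCc1ccccc1)[C@H](O[Si](C)(C)C(C)(C)C)[C@H](OCOC)CC#CO[Si](C(C)C)(C(C)C)C(C)C
A6 | alternative 2 | 3-(benzyloxy)cyclobut-2-en-1-one | O=C1CC(OCc2ccccc2)=C1
A7 | alternative 2 | 5-(benzyloxy)-2-{(2R,3S)-3-[3,5-bis(benzyloxy)-4-methoxyphenyl]-3-[(tert-butyldimethylsilyl)oxy]-2-(methoxymethoxy)propyl}-3-[(triisopropylsilyl)oxy]phenol | COc1c(OCc2ccccc2)cc(cc1OCc1ccccc1)[C@H](O[Si](C)(C)C(C)(C)C)[C@H](OCOC)Cc1c(O)cc(OCc2ccccc2)cc1O[Si](C(C)C)(C(C)C)C(C)C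
A8 | alternative 3 | (R)-3-[3,5-bis(benzyloxy)-2-ethenylphenoxy]-3-[3,5-bis(benzyloxy)-4-methoxyphenyl]prop-1-en-2-yl 3,4,5-tris(benzyloxy)benzoate | COc1c(OCc2ccccc2)cc(cc1OCc1ccccc1)[C@@H](Oc1cc(OCc2ccccc2)cc(OCc2ccccc2)c1C=C)C(=C)OC(=O)c1cc(OCc2ccccc2)c(OCc2ccccc2)c(OCc2ccccc2)c1
A9 | alternative 3 | (R)-5,7-bis(benzyloxy)-2-[3,5-bis(benzyloxy)-4-methoxyphenyl]-2H-chromen-3-yl 3,4,5-tris(benzyloxy)benzoate | COc1c(OCc2ccccc2)cc(cc1OCc1ccccc1)[C@H]1Oc2cc(OCc3ccccc3)cc(OCc3ccccc3)c2C=C1OC(=O)c1cc(OCc2ccccc2)c(OCc2ccccc2)c(OCc2ccccc2)c1
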